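The earlier runs and the new flask were computed for substances that don't exist, and the scatter is random.

The easy step came first: in the last row of the dawn run I added E and L and found 0.0100 M of the L charge missing, close to the 0.010 M of Z. So I let each Z remove one L.

| flask | L | X | Z | temperature | remark | time |
|---|---|---|---|---|---|---|
| dusk | 0.043 M | 0.22 M | 0.010 M | 105 °C | run made earlier |  |
| dawn | 0.13 M | 0.22 M | 0.010 M | 116 °C | run made earlier |  |
| autumn | 0.26 M | 0.22 M | 0.010 M | 105 °C | run made earlier |  |
| Friday's | 0.10 M | 0.220 M | 0.0100 M | 110 °C |  | 8.0 h |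
| Thursday's | 0.30 M | 0.220 M | 0.0100 M | 110 °C |  | 8.0 h |
| Sunday's | 0.12 M | 0.220 M | 0.0100 M | 110 °C |  | 8.0 h |
| Saturday's | 0.20 M | 0.220 M | 0.0100 M | 110 °C |  | 8.0 h |
| Monday's | 0.060 M | 0.220 M | 0.0100 M | 110 °C |  | 8.0 h |

| run | time / h | E / % | L / % |
|---|---|---|---|
| dusk | 0.333 | 34.2 | 54.3 |
| dusk | 0.667 | 50.5 | 34.1 |
| dusk | 1.00 | 59.7 | 22.9 |
| dusk | 2.00 | 67.0 | 14.1 |
| dusk | 4.00 | 67.0 | 11.9 |
| dawn | 0.333 | 48.8 | 44.1 |
| dawn | 0.667 | 55.1 | 37.2 |
| dawn | 1.00 | 55.6 | 36.5 |
| dawn | 2.00 | 56.0 | 36.6 |
| dawn | 4.00 | 55.6 | 36.7 |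
| autumn | 0.333 | 27.9 | 67.5 |
| autumn | 0.667 | 38.8 | 58.1 |
| autumn | 1.00 | 41.3 | 55.1 |
| autumn | 2.00 | 42.6 | 53.2 |
| autumn | 4.00 | 42.8 | 52.8 |

(readings scatter by 0.3 percentage points)

- the flasks by amount of E, in percent of the L charged, highest first, at 8.0 h (Friday's / Thursday's / Sunday's / Saturday's / Monday's)
- the amount of E, in percent of the L charged of the flask you put first, at 8.0 h
- the amount of E, in percent of the L charged of the flask you put last, at 8.0 h

The dawn rows stood still from 1.00 h with L left over, so I supposed a balance: each E comes with one unseen partner and costs one X. I then read the last rows through the quotient [E] squared over [L][X]. The dusk row gave 0.848. The autumn row, at the same temperature but with 0.26 M of L against 0.043 M, gave 0.830, nearly the same. The dawn row, at 116 °C, gave a lower 0.741.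

The dusk and autumn quotients lay close together, and 110 °C lies between 105 °C and 116 °C, not far from the middle. So I averaged the mean of those two with the dawn value and took the result as the stopping quotient, the value of that ratio at which a flask stands still: 0.790. Solving it with the L charge less Z, my own reckoning gave Monday's 65.4% and Thursday's 39.3%.

The forecast, reasoning differently, that “Turnover per Z therefore rises less than proportionally with L”, gave Monday's > Friday's > Sunday's > Saturday's > Thursday's, with 64% and 39.5%.

The flasks gave Monday's > Friday's > Sunday's > Saturday's > Thursday's, with 65.4% and 39.3%.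

    L + X ⇌ E + J (K = 0.790, k = 0.00270 M⁻¹ s⁻¹, Ea = 96.0 kJ mol⁻¹, ΔH = −9.00 kJ mol⁻¹)
    L + Z → Q (k = 0.0220 M⁻¹ s⁻¹, Ea = 57.0 kJ mol⁻¹)
    (constants at 110 °C)

Thursday's stopped at 39.3%, against 73.3% in the same flask with the back step taken away, because E and J fell back to L and X, the balance that 0.790 describes. This is thermodynamic control: a tenfold time changed nothing in Thursday's. For the neighbour of Monday's with 0.55 M of X, 0.790 gives 74.9%, and the computed flask gave 75.2%.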